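The furanone (O1, carbonyl C2, C3, enol carbon C4, C5) is disconnected to a cyclobutanone. Its four ring carbons C2–C3–C4–C5 are assembled first, and O1 is inserted later between C2 and C5 by a strain-driven Baeyer–Villiger oxidation. The key step is the stepwise [2+2] addition of (benzyloxymethyl)ketene to a twofold-symmetric chiral ketene acetal: it forms C2–C3 and then closes the four-membered ring through C4–C5. It exploits the 1,3-relationship of the lactone carbonyl C2 and the enolised ketone C4 across C3 in the furanone ring; C4 arrives as a ketal carbon that relays chirality to C5. The precursors are an acyclic acid chloride and a dioxolane ketene acetal. Ketal hydrolysis, C3-acylation and debenzylation finish the synthesis.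

Key step: step 3

Remark: furanone locants (O1, C2–C5, C6 for the CH2O carbon) are used for all intermediates; the 3-acyl tetronic acid is drawn as its C4 enol, its enol tautomers being one compound.
Remark: the sense of induction by the diol in step 3 is assigned by a test reaction; the configuration of 9 is to be confirmed before step 4.

Step 1
Reactants: 1 threo-1,2-diphenylethane-1,2-diol (one enantiomer); 2 2-bromo-1,1-diethoxyethane
Product: 3 2-(bromomethyl)-trans-4,5-diphenyl-1,3-dioxolane
Conditions: TsOH·H2O (cat.), toluene, 110 °C, EtOH distilled off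
Reagents that add atoms: none
Why: Acid-catalysed transacetalisation, driven by removal of ethanol; no bond to either carbinol carbon is broken, so both stereocentres are kept.

Step 2
Reactants: 3 2-(bromomethyl)-trans-4,5-diphenyl-1,3-dioxolane
Product: 4 trans-2-methylidene-4,5-diphenyl-1,3-dioxolane
Conditions: KOtBu, THF, 0 °C to rt
Reagents that add atoms: none
Why: E2 dehydrobromination with a hindered alkoxide, the standard route to cyclic ketene acetals from 2-(halomethyl)-1,3-dioxolanes; the stereocentres are remote from the reacting atoms.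

Step 3
Reactants: 5 3-(benzyloxy)propanoic acid; 4 trans-2-methylidene-4,5-diphenyl-1,3-dioxolane, the enantiomer that leads to (1R)-9
Product: 9 (1R)-1-[(benzyloxy)methyl]-trans-6,7-diphenyl-5,8-dioxaspiro[3.4]octan-2-one, via acid chloride 6 (not isolated), via ketene 7 (not isolated), via zwitterion 8 (not isolated)
Conditions: (COCl)2, DMF (cat.), CH2Cl2, rt, evaporate; then added over 4 h to 4 (1.5 equiv), Et3N (1.3 equiv), CH2Cl2, 0 °C to rt; epimers separated on silica
Reagents that add atoms: none
Why: Triethylamine dehydrochlorinates acid chloride 6 to aldoketene 7; the nucleophilic CH2 terminus of ketene acetal 4 (future C3) adds to the ketene carbonyl carbon (C2) to give zwitterion 8, an enolate paired with a 1,3-dioxolan-2-ylium ion, and the enolate carbon C5 then attacks the cationic C4, closing the cyclobutanone through the C4–C5 bond (4-exo-trig collapse of the ion pair, the second bond of a stepwise [2+2]). This is the established [2+2] cycloaddition of in situ ketenes with ketene acetals to 3,3-dialkoxycyclobutanones, the regiochemistry being fixed by the polarity of both partners. The only new stereocentre, C5, is set relative to the twofold-symmetric trans-diphenyldioxolane (which leaves the spiro carbon C4 non-stereogenic): CH2OBn should take the face of the four-membered ring on which the neighbouring O–CH turns its hydrogen, not its phenyl, towards C5, so the enantiomer of 4 decides whether this is the (1R) epimer that maps onto (S)-C5 of the target. The bias is expected to be moderate; the other spiro epimer is a diastereomer, is removed on silica and, being enolisable at C5, can be re-equilibrated with amine and recycled. The step needs ring closure of 8 to outrun proton transfer (which would give an acyclic acyl ketene acetal) and ketene dimerisation; slow addition of 6 to excess 4 and amine keeps free ketene low.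

Step 4
Reactants: 9 (1R)-1-[(benzyloxy)methyl]-trans-6,7-diphenyl-5,8-dioxaspiro[3.4]octan-2-one
Product: 10 (6S)-6-[(benzyloxy)methyl]-trans-2,3-diphenyl-1,4,7-trioxaspiro[4.4]nonan-8-one
Conditions: mCPBA, NaHCO3, CH2Cl2, 0 °C to rt
Reagents that add atoms: mCPBA (O=C(OO)c1cccc(Cl)c1)
Why: Baeyer–Villiger oxidation, driven by release of cyclobutanone strain: in the Criegee adduct the more substituted α-carbon C5 migrates to oxygen with retention of configuration, which inserts O1 between C2 and C5 and turns (1R)-9 into the (S)-C5 lactone, while the bicarbonate buffer keeps the ketal intact.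

Step 5
Reactants: 10 (6S)-6-[(benzyloxy)methyl]-trans-2,3-diphenyl-1,4,7-trioxaspiro[4.4]nonan-8-one
Product: 11 (5S)-5-[(benzyloxy)methyl]-4-hydroxyfuran-2(5H)-one
Conditions: TFA/H2O (9:1), rt
Reagents that add atoms: water (O)
Why: Acid opens the ketal (β-elimination to the 4-alkoxybutenolide, then hydrolysis of this vinylogous ester) and so unmasks C4 as the enolised ketone of the tetronic acid; C5 does not enolise under acid, the benzyl ether survives and the diol is recovered.

Step 6
Reactants: 12 (S)-1-bromo-2-methylbutane; 13 12-bromododecanoic acid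
Product: 16 (S)-14-methylhexadecanoic acid, via Grignard reagent 14 (not isolated), via magnesium carboxylate 15 (not isolated)
Conditions: 12, Mg, THF; 13, MeMgCl (1.0 equiv), THF, −20 °C; combined, Li2CuCl4 (2 mol %), −20 °C to rt; aq. HCl
Reagents that add atoms: none
Why: Copper-catalysed sp3–sp3 cross-coupling of a Grignard reagent with a primary bromide (Kochi-type), run on the magnesium carboxylate so that no ester protection is needed; the stereocentre of 12 is β to magnesium and stays (S).

Step 7
Reactants: 11 (5S)-5-[(benzyloxy)methyl]-4-hydroxyfuran-2(5H)-one; 16 (S)-14-methylhexadecanoic acid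
Product: 18 (5S)-5-[(benzyloxy)methyl]-4-hydroxy-3-[(14S)-14-methylhexadecanoyl]furan-2(5H)-one, via enol ester 17 (not isolated)
Conditions: DCC, DMAP (1.3 equiv), CH2Cl2, 0 °C to rt; aq. HCl work-up
Reagents that add atoms: none
Why: Carbodiimide O-acylation of the acidic C4 enol gives enol ester 17, which DMAP converts by 1,3-O-to-C acyl transfer (Steglich/Fries-type) into the chelated, thermodynamically favoured 3-acyl tetronic acid, as is standard for 5-substituted tetronic acids; C5 is not touched.

Step 8
Reactants: 18 (5S)-5-[(benzyloxy)methyl]-4-hydroxy-3-[(14S)-14-methylhexadecanoyl]furan-2(5H)-one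
Product: 19 (5S)-4-hydroxy-5-(hydroxymethyl)-3-[(14S)-14-methylhexadecanoyl]furan-2(5H)-one
Conditions: H2 (1 atm), Pd/C, EtOAc, rt
Reagents that add atoms: none
Why: Hydrogenolysis of the benzyl ether over Pd/C; the enolised tricarbonyl unit and the saturated chain are inert, so both stereocentres are unchanged.

Compound list
1 | threo-1,2-diphenylethane-1,2-diol (one enantiomer; the structures do not show its hand, here or in 3, 4, 8–10 and F7) | OC(c1ccccc1)C(O)c1ccccc1 | starting material
2 | 2-bromo-1,1-diethoxyethane | CCOC(CBr)OCC | starting material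
3 | 2-(bromomethyl)-trans-4,5-diphenyl-1,3-dioxolane | BrCC1OC(c2ccccc2)C(c2ccccc2)O1 | intermediate
4 | trans-2-methylidene-4,5-diphenyl-1,3-dioxolane | C=C1OC(c2ccccc2)C(c2ccccc2)O1 | intermediate
5 | 3-(benzyloxy)propanoic acid | OC(=O)CCOCc1ccccc1 | starting material
6 | 3-(benzyloxy)propanoyl chloride | ClC(=O)CCOCc1ccccc1 | intermediate
7 | 3-(benzyloxy)prop-1-en-1-one, (benzyloxymethyl)ketene | O=C=CCOCc1ccccc1 | intermediate
8 | zwitterion: 4-(benzyloxy)-1-(trans-4,5-diphenyl-1,3-dioxolan-2-ylium-2-yl)but-2-en-2-olate | [O-]C(=CCOCc1ccccc1)CC1=[O+]C(c2ccccc2)C(c2ccccc2)O1 | intermediate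
9 | (1R)-1-[(benzyloxy)methyl]-trans-6,7-diphenyl-5,8-dioxaspiro[3.4]octan-2-one | O=C1CC2(OC(c3ccccc3)C(c3ccccc3)O2)[C@@H]1COCc1ccccc1 | intermediate
10 | (6S)-6-[(benzyloxy)methyl]-trans-2,3-diphenyl-1,4,7-trioxaspiro[4.4]nonan-8-one | O=C1CC2(OC(c3ccccc3)C(c3ccccc3)O2)[C@H](COCc2ccccc2)O1 | intermediate
11 | (5S)-5-[(benzyloxy)methyl]-4-hydroxyfuran-2(5H)-one | O=C1C=C(O)[C@H](COCc2ccccc2)O1 | intermediate
12 | (S)-1-bromo-2-methylbutane | CC[C@H](C)CBr | starting material
13 | 12-bromododecanoic acid | OC(=O)CCCCCCCCCCCBr | starting material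
14 | (S)-2-methylbutylmagnesium bromide | CC[C@H](C)C[Mg]Br | intermediate
15 | chloromagnesium 12-bromododecanoate | [O-]C(=O)CCCCCCCCCCCBr.[Mg+2].[Cl-] | intermediate
16 | (S)-14-methylhexadecanoic acid | CC[C@H](C)CCCCCCCCCCCCC(=O)O | intermediate
17 | (2S)-2-[(benzyloxy)methyl]-5-oxo-2,5-dihydrofuran-3-yl (14S)-14-methylhexadecanoate | CC[C@H](C)CCCCCCCCCCCCC(=O)OC1=CC(=O)O[C@H]1COCc1ccccc1 | intermediate
18 | (5S)-5-[(benzyloxy)methyl]-4-hydroxy-3-[(14S)-14-methylhexadecanoyl]furan-2(5H)-one | CC[C@H](C)CCCCCCCCCCCCC(=O)C1=C(O)[C@H](COCc2ccccc2)OC1=O | intermediate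
19 | (5S)-4-hydroxy-5-(hydroxymethyl)-3-[(14S)-14-methylhexadecanoyl]furan-2(5H)-one | CC[C@H](C)CCCCCCCCCCCCC(=O)C1=C(O)[C@H](CO)OC1=O | target

Total step count: 8. Longest linear sequence: 7 steps (steps 1, 2, 3, 4, 5, 7 and 8).

Steps most likely to fail

Step 3. The ion pair 8 may close with little facial discrimination, because the phenyl groups of the auxiliary are remote from C5, so that much of the material ends up as the unwanted spiro epimer. The fallback drops the auxiliary and sets C5 with an enzyme. Setting out from 5, the same ketene (via 6 and 7) is added to commercial 1,1-diethoxyethene to give racemic 2-[(benzyloxy)methyl]-3,3-diethoxycyclobutan-1-one F1. Its C5 is α to the ketone and epimerises through the enol, so a Baeyer–Villiger monooxygenase of the cyclohexanone monooxygenase family (whole cells, air, pH 9) should convert it under dynamic kinetic resolution into (S)-5-[(benzyloxy)methyl]-4,4-diethoxyoxolan-2-one F2. Aqueous acid then hydrolyses the diethyl ketal, which returns to the route at 11.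

Step 5. The diphenyldioxolane may resist acid and stall at the 4-alkoxybutenolide stage, or the acid forced on it may strip the benzyl ether. The fallback removes the diol reductively and changes the protecting group. Setting out from 10, hydrogenolysis (H2, Pd(OH)2/C, MeOH) cleaves both benzylic C–O bonds of the ketal and the benzyl ether and gives (S)-4-hydroxy-5-(hydroxymethyl)furan-2(5H)-one F3. Silylation (TBDPSCl, imidazole; the enol silyl ether falls off on aqueous work-up) gives (S)-5-{[(tert-butyldiphenylsilyl)oxy]methyl}-4-hydroxyfuran-2(5H)-one F4. Acylation with 16 under the conditions of step 7 gives (5S)-5-{[(tert-butyldiphenylsilyl)oxy]methyl}-4-hydroxy-3-[(14S)-14-methylhexadecanoyl]furan-2(5H)-one F5, and HF·pyridine removes the silyl group, which returns to the route at 19.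

Step 7. Acyl transfer may stop at enol ester 17, or DMAP may epimerise C5 through the dienolate. The fallback attaches the acyl group before the tetronic acid is unmasked. Setting out from 10 and 16, the acid 16 is converted with oxalyl chloride into (S)-14-methylhexadecanoyl chloride F6. The lithium enolate of 10 (LiHMDS, 2 equiv, THF, −78 °C, kept cold so that the ketal oxygen is not lost by β-elimination) is C-acylated by F6 in a crossed Claisen condensation. This gives (6S)-6-[(benzyloxy)methyl]-9-[(14S)-14-methylhexadecanoyl]-trans-2,3-diphenyl-1,4,7-trioxaspiro[4.4]nonan-8-one F7 as a mixture at C9, which does not matter. TFA/H2O then cleaves the ketal as in step 5, which returns to the route at 18.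

Further compounds
F1 | step 3 | 2-[(benzyloxy)methyl]-3,3-diethoxycyclobutan-1-one (racemic) | CCOC1(OCC)CC(=O)C1COCc1ccccc1
F2 | step 3 | (S)-5-[(benzyloxy)methyl]-4,4-diethoxyoxolan-2-one | CCOC1(OCC)CC(=O)O[C@H]1COCc1ccccc1
F3 | step 5 | (S)-4-hydroxy-5-(hydroxymethyl)furan-2(5H)-one | O=C1C=C(O)[C@H](CO)O1
F4 | step 5 | (S)-5-{[(tert-butyldiphenylsilyl)oxy]methyl}-4-hydroxyfuran-2(5H)-one | O=C1C=C(O)[C@H](CO[Si](c2ccccc2)(c2ccccc2)C(C)(C)C)O1
F5 | step 5 | (5S)-5-{[(tert-butyldiphenylsilyl)oxy]methyl}-4-hydroxy-3-[(14S)-14-methylhexadecanoyl]furan-2(5H)-one | CC[C@H](C)CCCCCCCCCCCCC(=O)C1=C(O)[C@H](CO[Si](c2ccccc2)(c2ccccc2)C(C)(C)C)OC1=O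
F6 | step 7 | (S)-14-methylhexadecanoyl chloride | CC[C@H](C)CCCCCCCCCCCCC(=O)Cl
F7 | step 7 | (6S)-6-[(benzyloxy)methyl]-9-[(14S)-14-methylhexadecanoyl]-trans-2,3-diphenyl-1,4,7-trioxaspiro[4.4]nonan-8-one | CC[C@H](C)CCCCCCCCCCCCC(=O)C1C(=O)O[C@@H](COCc2ccccc2)C12OC(c3ccccc3)C(c3ccccc3)O2
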